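Late in a run the intermediate of this scheme leaves by two exits, coupling to target and decay to side product, so the meeting took the split between them as its subject.

in all of them: starting material 0.10 M; coupling partner 1.50 equiv; free catalyst 0.55 mol%; second catalyst 11 mol%; time 30 h
- south-east: temperature 40 °C
- east: temperature 20 °C
- west: temperature 60 °C

    starting material + free catalyst ⇌ free catalyst + intermediate (K1 = 0.39, k1 = 640 M⁻¹ h⁻¹, Ea1 = 41.0 kJ mol⁻¹, ΔH1 = −48.0 kJ mol⁻¹)
    coupling partner + second catalyst + intermediate ⇌ second catalyst + target (K2 = 180 M⁻¹, k2 = 44 M⁻² h⁻¹, Ea2 = 38.0 kJ mol⁻¹, ΔH2 = 33.0 kJ mol⁻¹)
    intermediate → side product (k3 = 0.32 h⁻¹, Ea3 = 112 kJ mol⁻¹)
    starting material + coupling partner → uncatalysed product (k4 = 0.023 M⁻¹ h⁻¹, Ea4 = 70.0 kJ mol⁻¹)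
    (constants at 60 °C)

- constants are those at 60 °C; use the activation energies and enthalpies for any other temperature

* the best flask by amount of target, in percent of the starting material charged; "all alike" if 1.5 percentage points covers them all (south-east / east / west / all alike)
* amount of target at the end, in percent of the starting material charged, south-east
* amount of target at the end, in percent of the starting material charged, east
* amount of target at the end, in percent of the starting material charged, west

Minutes. The kineticist pointed out that, with [coupling partner] and [second catalyst] held at their charges, coupling is pseudo-first-order, so both exits are first order in [intermediate]. The mean of the intermediate curve over the run then multiplies both exits alike and cancels from their quotient. For west she found 0.227, and named this the exit ratio S, the pseudo-first-order coupling constant over the decay constant at the temperature of the flask, a selectivity factor. Cooling raises it, since decay has the higher activation energy: south-east has 1.25 and east 8.69.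

The process chemist objected that a ratio gives the split and not the amount, and asked how much of the charge passes an exit in the time. The kineticist answered that, once the first step has relaxed, the intermediate may be taken as the fraction K/(1+K) of the pool of starting material plus intermediate, and the pool as decaying first order at the sum of both exit constants times that fraction. K is 0.39 in west, 1.18 in south-east and 4.15 in east. The clock starts after the relaxation time of the first step, 0.797 h in west, 3.96 h in south-east and 17.3 h in east, the longest. The part of the pool passed through the exits is then reckoned at 96.0% in west, 53.6% in south-east and 12.0% in east, and the share S/(1+S) of it is counted as target.

The process chemist then corrected for the mean: averaged over the run, [coupling partner] was put below its charge by half the target made, and target was scaled down by the ratio of that mean to the charge. The uncatalysed step and the undoing of target were set aside. The minuted reckoning gives 26.8% for south-east, 10.4% for east and 16.7% for west, so the best flask is south-east.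

The forecast puts south-east first, with 25% there, 12% in east and 16.5% in west, on the ground that “this middle temperature gives the most target”, each figure a little apart from ours.

The simulation gives south-east as best, with 24.8% there, 11.7% in east and 15.0% in west.

West ends with target over side product at 0.201, against the reckoned 0.227. The decay exit holds west down: the same run without it reaches 35.9% instead of 15.0%, the largest single effect, yet 25% of what is missing.

For the neighbour of west with 0.600 equiv of coupling partner, S scales with the charge to 0.0908. That flask ends with 6.62% target and 82.8% side product, a quotient of 0.0800.

Its constants are assumed.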